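**Retrosynthetic overview**
- The CH2–aryl bond on the ring without C-methyl (ring A) is cut last: 2,4-dihydroxy-6-methoxyacetophenone attacks through C3 an ortho-quinone methide of the C-methyl ring (ring B), released from a Mannich base made in the same flask.
- Key disconnection in both monomers: the aryl C–OMe bond ortho to the acetyl group, traced back to a C–H bond of 2,4-dihydroxyacetophenone (ring A) and of 2,4-dihydroxy-3-methylacetophenone (ring B).
- That C–O bond is made by a one-pot carbonyl-directed C–H borylation and copper-mediated methoxylation on the unprotected phenols, which fixes the oxygen pattern without protecting groups.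
- No ring is built; both benzene rings are bought intact. Order: two parallel C–O bond formations, then the CH2 bridge.

Assumption: the target has no stereocentre and is achiral, so "single enantiomer" means the one constitution given and no stereocontrol is needed.

**Step 1**
Reactants: 1 2,4-dihydroxyacetophenone [1-(2,4-dihydroxyphenyl)ethanone]; 2 bis(pinacolato)diboron (B2pin2); 3 methanol
Product: 7 1-(2,4-dihydroxy-6-methoxyphenyl)ethanone, via O-borylated ketone 4 (not isolated), via C6-borylated ketone 5 (not isolated), via dihydroxy arylboronate 6 (not isolated)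
Conditions: B2pin2 (2.2 equiv), [Ir(OMe)(cod)]2 (2.5 mol%), AsPh3 (5 mol%), octane, 25 then 110 °C; evaporate; then MeOH, Cu(OAc)2 (2.5 equiv), pyridine, 4 Å MS, N2, 50 °C; aqueous EDTA work-up
Reagents that add atoms: methanol, CO
Why: Proposed new method: B2pin2 under iridium catalysis first turns both O–H groups into O–Bpin groups (H2 is lost), which removes the O–H···O=C hydrogen bond that locks the carbonyl away from C6 and masks the phenols, the free carbonyl then binds the AsPh3-ligated tris(boryl) trivalent iridium centre and delivers it to the only ortho C–H (C6), and after methanolysis of the O–Bpin groups the remaining C–Bpin bond transmetalates to divalent copper, disproportionation gives an aryl(methoxo) trivalent copper species and C–O reductive elimination closes the aryl methyl ether; the closest known reaction types are the carbonyl-directed iridium-catalysed ortho C–H borylation of simple aryl ketones and the Chan–Lam etherification of arylboronic esters, neither shown on free dihydroxyaryl ketones nor joined into a net C–H to C–OMe exchange; no stereocentre is formed.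

**Step 2**
Reactants: 8 2,4-dihydroxy-3-methylacetophenone [1-(2,4-dihydroxy-3-methylphenyl)ethanone]; 2 bis(pinacolato)diboron (B2pin2); 3 methanol
Product: 12 1-(2,4-dihydroxy-6-methoxy-3-methylphenyl)ethanone, via O-borylated ketone 9 (not isolated), via C6-borylated ketone 10 (not isolated), via dihydroxy arylboronate 11 (not isolated)
Conditions: B2pin2 (2.2 equiv), [Ir(OMe)(cod)]2 (2.5 mol%), AsPh3 (5 mol%), octane, 25 then 110 °C; evaporate; then MeOH, Cu(OAc)2 (2.5 equiv), pyridine, 4 Å MS, N2, 50 °C; aqueous EDTA work-up
Reagents that add atoms: methanol, CO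
Why: Proposed new method: the same one-pot sequence as in step 1 (in-situ O–Bpin masking, carbonyl-directed iridium-catalysed borylation of the single ortho C–H at C6, then Chan–Lam-type C–O coupling at copper with methanol), so the methoxy group can only enter para to the C-methyl group; the closest known reaction types are again the directed ortho C–H borylation of aryl ketones and the Chan–Lam etherification of arylboronic esters; no stereocentre is formed.

**Step 3**
Reactants: 12 1-(2,4-dihydroxy-6-methoxy-3-methylphenyl)ethanone; 13 N,N,N',N'-tetramethylmethanediamine [bis(dimethylamino)methane]; 7 1-(2,4-dihydroxy-6-methoxyphenyl)ethanone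
Product: 16 1-{3-[(3-acetyl-2,6-dihydroxy-4-methoxyphenyl)methyl]-4,6-dihydroxy-2-methoxy-5-methylphenyl}ethanone (the target, achiral), via Mannich base 14 (not isolated), via ortho-quinone methide 15 (not isolated)
Conditions: CH2(NMe2)2 (1.0 equiv), 1,4-dioxane, 25 to 50 °C; then 7 (2.5 equiv), 100 °C, N2 sweep; excess 7 recovered on chromatography
Reagents that add atoms: N,N,N',N'-tetramethylmethanediamine, CN(C)CN(C)C
Why: Mannich reaction at C5, the only free ring carbon of 12, then thermal loss of dimethylamine to ortho-quinone methide 15 and Friedel–Crafts-type conjugate addition of 7 through C3 (its most electron-rich carbon, flanked by two OH groups), while 14 cannot self-condense because its ring is fully substituted and the neutral, alkali-free medium avoids scrambling of the methylene bridge; no stereocentre is formed.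

**Compound list**
1 | 1-(2,4-dihydroxyphenyl)ethanone (2,4-dihydroxyacetophenone) | CC(=O)c1ccc(O)cc1O | starting material
2 | bis(pinacolato)diboron, B2pin2 | CC1(C)OB(OC1(C)C)B1OC(C)(C)C(C)(C)O1 | starting material
3 | methanol | CO | starting material
4 | 1-[2,4-bis(4,4,5,5-tetramethyl-1,3,2-dioxaborolan-2-yloxy)phenyl]ethanone | CC(=O)c1ccc(OB2OC(C)(C)C(C)(C)O2)cc1OB1OC(C)(C)C(C)(C)O1 | intermediate
5 | 1-[2,4-bis(4,4,5,5-tetramethyl-1,3,2-dioxaborolan-2-yloxy)-6-(4,4,5,5-tetramethyl-1,3,2-dioxaborolan-2-yl)phenyl]ethanone | CC(=O)c1c(B2OC(C)(C)C(C)(C)O2)cc(OB2OC(C)(C)C(C)(C)O2)cc1OB1OC(C)(C)C(C)(C)O1 | intermediate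
6 | 1-[2,4-dihydroxy-6-(4,4,5,5-tetramethyl-1,3,2-dioxaborolan-2-yl)phenyl]ethanone | CC(=O)c1c(B2OC(C)(C)C(C)(C)O2)cc(O)cc1O | intermediate
7 | 1-(2,4-dihydroxy-6-methoxyphenyl)ethanone | COc1cc(O)cc(O)c1C(C)=O | intermediate
8 | 1-(2,4-dihydroxy-3-methylphenyl)ethanone (2,4-dihydroxy-3-methylacetophenone) | CC(=O)c1ccc(O)c(C)c1O | starting material
9 | 1-[3-methyl-2,4-bis(4,4,5,5-tetramethyl-1,3,2-dioxaborolan-2-yloxy)phenyl]ethanone | CC(=O)c1ccc(OB2OC(C)(C)C(C)(C)O2)c(C)c1OB1OC(C)(C)C(C)(C)O1 | intermediate
10 | 1-[3-methyl-2,4-bis(4,4,5,5-tetramethyl-1,3,2-dioxaborolan-2-yloxy)-6-(4,4,5,5-tetramethyl-1,3,2-dioxaborolan-2-yl)phenyl]ethanone | CC(=O)c1c(B2OC(C)(C)C(C)(C)O2)cc(OB2OC(C)(C)C(C)(C)O2)c(C)c1OB1OC(C)(C)C(C)(C)O1 | intermediate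
11 | 1-[2,4-dihydroxy-3-methyl-6-(4,4,5,5-tetramethyl-1,3,2-dioxaborolan-2-yl)phenyl]ethanone | CC(=O)c1c(B2OC(C)(C)C(C)(C)O2)cc(O)c(C)c1O | intermediate
12 | 1-(2,4-dihydroxy-6-methoxy-3-methylphenyl)ethanone | COc1cc(O)c(C)c(O)c1C(C)=O | intermediate
13 | N,N,N',N'-tetramethylmethanediamine | CN(C)CN(C)C | starting material
14 | 1-{3-[(dimethylamino)methyl]-4,6-dihydroxy-2-methoxy-5-methylphenyl}ethanone | COc1c(CN(C)C)c(O)c(C)c(O)c1C(C)=O | intermediate
15 | 4-acetyl-3-hydroxy-5-methoxy-2-methyl-6-methylidenecyclohexa-2,4-dien-1-one | C=C1C(=O)C(C)=C(O)C(C(C)=O)=C1OC | intermediate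
16 | 1-{3-[(3-acetyl-2,6-dihydroxy-4-methoxyphenyl)methyl]-4,6-dihydroxy-2-methoxy-5-methylphenyl}ethanone (achiral) | COc1cc(O)c(Cc2c(O)c(C)c(O)c(C(C)=O)c2OC)c(O)c1C(C)=O | target

**Step count**
Total steps: 3 (steps 1 and 2 run in parallel). Longest linear sequence: 2 steps (8 to 12 to 16, or 1 to 7 to 16).

**Steps most likely to fail**

Step 2 (the proposed new method on the more hindered ketone 8). The 2-O–Bpin group sits between the acetyl and the methyl group, so its boron may hold the carbonyl and slow the directed borylation. The ortho-acyl arylboronate 11 may also lose boron by protonation before it couples at copper; this returns 8, never a wrong isomer. The fallback uses known chemistry, sets out from 7 and comes back at 12. It is nuclear C-methylation of 7 (MeI 1.1 equiv, NaOMe, MeOH, 0 to 25 °C), which goes mainly at C3 between the two hydroxyl groups. The 5-methyl and 3,5-dimethyl by-products are removed by chromatography. This fallback makes no compound outside the list (F0).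

Step 1 (the proposed new method). The risks are the same as for step 2: a sluggish directed borylation, protodeboronation of 6, and O-arylation or oxidation of the free phenols by divalent copper. The fallback uses known chemistry, sets out from 1 and comes back at 7.
- 1 is benzylated on both oxygens (BnBr, K2CO3, DMF, 80 °C) to 1-[2,4-bis(benzyloxy)phenyl]ethanone F1.
- F1 has no O–H and is an ordinary aryl ketone for the known carbonyl-directed iridium-catalysed ortho-borylation (B2pin2, [Ir(OMe)(cod)]2, AsPh3, octane, 110 °C), which gives 1-[2,4-bis(benzyloxy)-6-(4,4,5,5-tetramethyl-1,3,2-dioxaborolan-2-yl)phenyl]ethanone F2.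
- Oxidation (NaBO3·4H2O, THF/H2O) gives 1-[2,4-bis(benzyloxy)-6-hydroxyphenyl]ethanone F3.
- O-methylation of this single phenol (MeI, K2CO3, acetone, reflux) gives 1-[2,4-bis(benzyloxy)-6-methoxyphenyl]ethanone F4.
- Hydrogenolysis (H2, Pd/C, EtOAc, 25 °C) returns 7.

Step 3 (bridge formation). Ketone 7 has two nucleophilic ring carbons, so some C5-linked isomer and some doubly alkylated 7 can form, and these may be hard to separate from 16. The fallback reverses the roles of the rings and settles the regiochemistry at a stage that can be purified; it sets out from 7 and comes back at 16.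
- A classical Mannich reaction of 7 (aqueous Me2NH, aqueous CH2O, EtOH, 20 °C) gives 1-{3-[(dimethylamino)methyl]-2,4-dihydroxy-6-methoxyphenyl}ethanone F5, which is recrystallised free of its C5 isomer.
- F5 is added slowly to 12 (3 equiv) in 1,4-dioxane at 100 °C and loses dimethylamine to 4-acetyl-5-hydroxy-3-methoxy-6-methylidenecyclohexa-2,4-dien-1-one F6.
- F6 is captured by C5 of 12, its only free ring carbon, to give 16.

**Further compounds**
F1 | step 1 | 1-[2,4-bis(benzyloxy)phenyl]ethanone | CC(=O)c1ccc(OCc2ccccc2)cc1OCc1ccccc1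
F2 | step 1 | 1-[2,4-bis(benzyloxy)-6-(4,4,5,5-tetramethyl-1,3,2-dioxaborolan-2-yl)phenyl]ethanone | CC(=O)c1c(B2OC(C)(C)C(C)(C)O2)cc(OCc2ccccc2)cc1OCc1ccccc1
F3 | step 1 | 1-[2,4-bis(benzyloxy)-6-hydroxyphenyl]ethanone | CC(=O)c1c(O)cc(OCc2ccccc2)cc1OCc1ccccc1
F4 | step 1 | 1-[2,4-bis(benzyloxy)-6-methoxyphenyl]ethanone | COc1cc(OCc2ccccc2)cc(OCc2ccccc2)c1C(C)=O
F0 | step 2 | none | none
F5 | step 3 | 1-{3-[(dimethylamino)methyl]-2,4-dihydroxy-6-methoxyphenyl}ethanone | COc1cc(O)c(CN(C)C)c(O)c1C(C)=O
F6 | step 3 | 4-acetyl-5-hydroxy-3-methoxy-6-methylidenecyclohexa-2,4-dien-1-one | C=C1C(=O)C=C(OC)C(C(C)=O)=C1O
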